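**Plan**

Numbering: C1 quaternary fusion carbon (CH3), C2 and C3 CH2, C4 isopropyl carbinol, C5 fusion CH (ring A, five-membered); C6 acyloxy CH, C7=C8(CH3), C9, C10 complete ring B (seven-membered).
Cuts: first the ester at C6–O; then, with C7=C8 moved back to C8=C9 and C6 at the enol ether level, the C1–C10 bond with C6–C8 rejoined. In ring B a lone CH2 (C7) separates oxygenated C6 from methyl-bearing C8 and C1 is bonded to C10, which is the 1,4-diene left by a [3,3] shift of a C6–C7–C8 cyclopropane carrying the C5=C1 and C9=C10 alkenes on one face.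
Further cuts: C6–C8 and C7–C8 (carbenoid C8 added to a C6=C7 enol ether, delivered through C9 as an ester of the C4 oxygen); C5–C6 (Stille); C1=C2 (ring-closing metathesis); C3–C4 (enolate allylation).
Forward order: ring A by metathesis, then the lactone-bridged cyclopropane, then ring B by the sigmatropic shift, then the ester.
Stereochemistry: C4 from (R)-2-hydroxy-3-methylbutanoic acid (alkylation of its pivalaldehyde acetal with retention); the C4–O tether sets cyclopropane C6/C8 and the cis alkenes; the stereospecific shift relays this to C1; C5 by equilibration to the cis-fused ketone; C6 by hydride addition on the face of H5.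

Key step: step 13

Assumption: the SMILES is read as the cis-fused isomer (C1 methyl and H5 on one face, the C4 and C6 oxygens on the other), and LiN(i-Pr)2 and KN(SiMe3)2 are used as purchased solutions.

**Route**

Step 1
Reactants: 1 (2R)-2-hydroxy-3-methylbutanoic acid
Product: 2 (2R,5R)-2-tert-butyl-5-(propan-2-yl)-1,3-dioxolan-4-one
Conditions: t-BuCHO, TsOH·H2O (cat.), pentane, reflux (Dean–Stark); cis isomer by crystallisation
Reagents that add atoms: 2,2-dimethylpropanal (pivalaldehyde), CC(C)(C)C=O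
Why: Acid-catalysed acetalisation of an α-hydroxy acid with pivalaldehyde should give mainly the cis dioxolanone, whose acetal carbon stores the chirality of the future C4 while that carbon is enolised.

Step 2
Reactants: 2 (2R,5R)-2-tert-butyl-5-(propan-2-yl)-1,3-dioxolan-4-one; 3 3-bromoprop-1-ene
Product: 5 (2R,5R)-2-tert-butyl-5-(propan-2-yl)-5-(prop-2-en-1-yl)-1,3-dioxolan-4-one, via lithium enolate 4 (not isolated)
Conditions: LiN(i-Pr)2, THF, −78 °C; then 3, −78 → −20 °C
Reagents that add atoms: none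
Why: Enolate alkylation with self-regeneration of the stereocentre: allyl bromide should attack anti to the tert-butyl group, so allyl replaces hydrogen with retention and the quaternary carbinol carbon (future C4, with C3) is R.

Step 3
Reactants: 5 (2R,5R)-2-tert-butyl-5-(propan-2-yl)-5-(prop-2-en-1-yl)-1,3-dioxolan-4-one
Product: 6 (2R)-2-hydroxy-N-methoxy-N-methyl-2-(propan-2-yl)pent-4-enamide
Conditions: MeNH(OMe)·HCl, i-PrMgCl, THF, −20 → 0 °C; aq. NH4Cl
Reagents that add atoms: N,O-dimethylhydroxylamine hydrochloride, CNOC.Cl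
Why: Weinreb amide formation by attack of the magnesium amide on the activated acylal carbonyl should open the dioxolanone, the hemiacetal alkoxide then losing pivalaldehyde to free the tertiary alcohol without touching the stereocentre.

Step 4
Reactants: 6 (2R)-2-hydroxy-N-methoxy-N-methyl-2-(propan-2-yl)pent-4-enamide; 7 (prop-1-en-2-yl)magnesium bromide
Product: 8 (4R)-4-hydroxy-2-methyl-4-(propan-2-yl)hepta-1,6-dien-3-one
Conditions: 7 (3.5 equiv), THF, 0 °C → rt; aq. NH4Cl
Reagents that add atoms: none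
Why: Weinreb ketone synthesis: after one equivalent has deprotonated the hydroxyl group, the chelated tetrahedral adduct should persist until work-up, so only one isopropenyl group (C1 and its methyl) is added.

Step 5
Reactants: 8 (4R)-4-hydroxy-2-methyl-4-(propan-2-yl)hepta-1,6-dien-3-one
Product: 9 (5R)-5-hydroxy-2-methyl-5-(propan-2-yl)cyclopent-2-en-1-one
Conditions: second-generation Grubbs catalyst (H2IMes)(PCy3)Cl2Ru=CHPh (5 mol %), CH2Cl2, 40 °C
Reagents that add atoms: none
Why: Ring-closing metathesis between the allyl group and the 1,1-disubstituted enone alkene should close ring A as a 2-methylcyclopentenone (C1=C2) with loss of ethene.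

Step 6
Reactants: 9 (5R)-5-hydroxy-2-methyl-5-(propan-2-yl)cyclopent-2-en-1-one; 10 propanoic anhydride
Product: 11 (1R)-3-methyl-2-oxo-1-(propan-2-yl)cyclopent-3-en-1-yl propanoate
Conditions: Sc(OSO2CF3)3 (2 mol %), MeCN, −20 °C
Reagents that add atoms: none
Why: Lewis-acid-catalysed acylation of a hindered tertiary alcohol by an anhydride (the α-keto carbinol does not ionise readily) masks the C4 oxygen and brings in C9, C8 and the C8 methyl group of the later tether.

Step 7
Reactants: 11 (1R)-3-methyl-2-oxo-1-(propan-2-yl)cyclopent-3-en-1-yl propanoate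
Product: 13 (1R)-3-methyl-1-(propan-2-yl)-2-[(trifluoromethanesulfonyl)oxy]cyclopent-2-en-1-yl propanoate, via lithium enolate 12 (not isolated)
Conditions: LiBH(s-Bu)3, THF, −78 °C; then N-(5-chloropyridin-2-yl)-N-(trifluoromethanesulfonyl)trifluoromethanesulfonamide, −78 → −20 °C; aq. NH4Cl
Reagents that add atoms: N-(5-chloropyridin-2-yl)-1,1,1-trifluoro-N-(trifluoromethanesulfonyl)methanesulfonamide, O=S(=O)(N(c1ccc(Cl)cn1)S(=O)(=O)C(F)(F)F)C(F)(F)F
Why: Reductive enol triflate formation: the bulky borohydride should add in conjugate fashion to the β-unsubstituted enone (the carbonyl is shielded by quaternary C4), giving the C5 enolate regiospecifically, and O-sulfonylation at −78 °C should outrun acyl transfer from the neighbouring ester.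

Step 8
Reactants: 13 (1R)-3-methyl-1-(propan-2-yl)-2-[(trifluoromethanesulfonyl)oxy]cyclopent-2-en-1-yl propanoate; 14 tributyl(1-ethoxyethenyl)stannane
Product: 15 (1R)-2-(1-ethoxyethenyl)-3-methyl-1-(propan-2-yl)cyclopent-2-en-1-yl propanoate
Conditions: Pd(PPh3)4 (5 mol %), LiCl, CuI (10 mol %), THF, 65 °C; aq. KF; Et3N-deactivated silica
Reagents that add atoms: none
Why: Stille coupling of an alkenyl triflate with an α-alkoxyvinylstannane forms C5–C6 and installs the C6=C7 enol ether directly, oxidative addition of zerovalent palladium to the triflate being much faster than ionisation of the hindered allylic ester.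

Step 9
Reactants: 15 (1R)-2-(1-ethoxyethenyl)-3-methyl-1-(propan-2-yl)cyclopent-2-en-1-yl propanoate
Product: 17 (1R)-2-(1-ethoxyethenyl)-3-methyl-1-(propan-2-yl)cyclopent-2-en-1-yl 2-diazopropanoate, via lithium ester enolate 16 (not isolated)
Conditions: LiN(i-Pr)2, THF, −78 °C; 4-O2NC6H4SO2N3, −78 → 0 °C; aq. NH4Cl
Reagents that add atoms: 4-nitrobenzenesulfonyl azide, [N-]=[N+]=NS(=O)(=O)c1ccc(cc1)[N+](=O)[O-]
Why: Direct diazo transfer (Regitz type) from an electron-poor sulfonyl azide to the ester enolate should turn the propanoate into the 2-diazopropanoate, and at −78 °C the enolate should neither undergo Ireland–Claisen rearrangement nor expel the allylic alkoxide.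

Step 10
Reactants: 17 (1R)-2-(1-ethoxyethenyl)-3-methyl-1-(propan-2-yl)cyclopent-2-en-1-yl 2-diazopropanoate
Product: 18 (2S,4R,7R)-2-ethoxy-4,10-dimethyl-7-(propan-2-yl)-6-oxatricyclo[5.3.0.0(2,4)]dec-1(10)-en-5-one
Conditions: Rh2(C6H10NO)4 (dirhodium tetrakis(caprolactamate), 1 mol %), CH2Cl2, 40 °C, slow addition of 17
Reagents that add atoms: none
Why: Intramolecular cyclopropanation of the electron-rich C6=C7 enol ether by the rhodium carbenoid at C8 (a homoallylic diazo ester closing a six-membered lactone; carboxamidate ligands disfavour β-hydride shift and C–H insertion) forms C6–C8 and C7–C8, the lactone forcing C9 and the cyclopentenyl group cis on the cyclopropane, while delivery from the face of the C4 oxygen with the C7 methylene turned away from quaternary C4 should set C6 as S and C8 as R.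

Step 11
Reactants: 18 (2S,4R,7R)-2-ethoxy-4,10-dimethyl-7-(propan-2-yl)-6-oxatricyclo[5.3.0.0(2,4)]dec-1(10)-en-5-one
Product: 19 (2S,4R,7R)-2-ethoxy-4,10-dimethyl-7-(propan-2-yl)-6-oxatricyclo[5.3.0.0(2,4)]dec-1(10)-en-5-ol (both epimers at the hemiacetal carbon)
Conditions: i-Bu2AlH (1.2 equiv), CH2Cl2, −78 °C; aq. potassium sodium tartrate (KNaC4H4O6)
Reagents that add atoms: none
Why: Partial reduction of a lactone to the lactol by a dialkylaluminium hydride, the tetrahedral aluminate being stable at −78 °C and the hindered carbonyl resisting a second hydride.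

Step 12
Reactants: 19 (2S,4R,7R)-2-ethoxy-4,10-dimethyl-7-(propan-2-yl)-6-oxatricyclo[5.3.0.0(2,4)]dec-1(10)-en-5-ol; 20 methyltriphenylphosphonium bromide
Product: 23 triethyl({(1R)-2-[(1R,2S)-2-ethenyl-1-ethoxy-2-methylcyclopropyl]-3-methyl-1-(propan-2-yl)cyclopent-2-en-1-yl}oxy)silane, via aldehyde alkoxide 21 (not isolated), via dienyl alkoxide 22 (not isolated)
Conditions: 20, KN(SiMe3)2, THF, 0 °C; add 19, 0 °C → rt; then Et3SiCl, 0 °C → rt
Reagents that add atoms: chlorotriethylsilane, CC[Si](Cl)(CC)CC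
Why: Wittig methylenation of the lactol through its ring-opened aldehyde turns C9 into the C9=C10 vinyl group without touching the cyclopropane stereocentres (C8 is quaternary), and the released tertiary potassium alkoxide is silylated in the same flask.

Step 13
Reactants: 23 triethyl({(1R)-2-[(1R,2S)-2-ethenyl-1-ethoxy-2-methylcyclopropyl]-3-methyl-1-(propan-2-yl)cyclopent-2-en-1-yl}oxy)silane
Product: 24 triethyl{[(3R,8aS)-4-ethoxy-6,8a-dimethyl-3-(propan-2-yl)-1,2,3,5,8,8a-hexahydroazulen-3-yl]oxy}silane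
Conditions: PhMe, 120 °C, sealed tube (base-washed glass)
Reagents that add atoms: none
Why: A concerted thermal [3,3]-sigmatropic shift through a boat transition state, in which the C5=C1 and C9=C10 alkenes both lie over the cyclopropane, breaks the donor-substituted C6–C8 bond as C1–C10 forms and leaves the C5=C6 enol ether and the C8=C9 alkene. The closest known reaction type is the cis-divinylcyclopropane to cycloheptadiene rearrangement of alkoxy- and siloxy-substituted substrates, including ones with a fully substituted alkene terminus. Ring B closes by ring enlargement from three to seven atoms, the new bond joining the two alkene termini inside a six-atom pericyclic array, so no polar cyclisation mode is involved. The new quaternary centre C1 is set stereospecifically by cyclopropane carbons C6 (R) and C8 (S): the vinyl arm can reach only the cyclopentene face that carries the C4 oxygen, so C10 bonds anti to the isopropyl group and the methyl group ends on the isopropyl face (8aS in 24, which becomes 1R in the target once the alkene has moved). The step needs the concerted path to outrun homolysis of C6–C8, which would scramble the geometry; this is secured by the cis geometry fixed in step 10, by strain release and by the absence of a cis alkyl C–H for a homodienyl hydrogen shift. The inward methyl on C1 raises the barrier, which is why heating in toluene is planned.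

Step 14
Reactants: 24 triethyl{[(3R,8aS)-4-ethoxy-6,8a-dimethyl-3-(propan-2-yl)-1,2,3,5,8,8a-hexahydroazulen-3-yl]oxy}silane
Product: 25 (3R,8aS)-6,8a-dimethyl-3-(propan-2-yl)-3-[(triethylsilyl)oxy]-1,2,3,3a,8,8a-hexahydroazulen-4(5H)-one (C3a epimers)
Conditions: (CO2H)2, THF/H2O, 0 °C → rt
Reagents that add atoms: water, O
Why: Enol ether hydrolysis under weak acid (as for 1-alkoxy-1,4-dienes from Birch reductions) should give the β,γ-unsaturated C6 ketone with the new C5 hydrogen, as C5 epimers that are converged in the next step, while the hindered tertiary silyl ether survives.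

Step 15
Reactants: 25 (3R,8aS)-6,8a-dimethyl-3-(propan-2-yl)-3-[(triethylsilyl)oxy]-1,2,3,3a,8,8a-hexahydroazulen-4(5H)-one
Product: 26 (3R,3aR,8aR)-6,8a-dimethyl-3-(propan-2-yl)-3-[(triethylsilyl)oxy]-2,3,3a,7,8,8a-hexahydroazulen-4(1H)-one
Conditions: DBU (0.3 equiv), PhMe, rt → 50 °C
Reagents that add atoms: none
Why: Base-mediated isomerisation of the β,γ-enone through the C7 dienolate moves the alkene to C7=C8, and enolisation at C5 should equilibrate the ring fusion to the cis isomer, in which C6 is anti to the isopropyl group and the angular methyl group is best accommodated.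

Step 16
Reactants: 26 (3R,3aR,8aR)-6,8a-dimethyl-3-(propan-2-yl)-3-[(triethylsilyl)oxy]-2,3,3a,7,8,8a-hexahydroazulen-4(1H)-one
Product: 27 (3R,3aS,4R,8aR)-6,8a-dimethyl-3-(propan-2-yl)-3-[(triethylsilyl)oxy]-1,2,3,3a,4,7,8,8a-octahydroazulen-4-ol
Conditions: NaBH4, CeCl3·7H2O, MeOH, −78 → −40 °C
Reagents that add atoms: none
Why: Luche 1,2-reduction of the enone, in which hydride should add to C6 on the convex face of the cis-fused bicycle, syn to H5 and anti to quaternary C4 with its silyloxy and isopropyl groups, placing the new hydroxyl group on the face of the C4 oxygen.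

Step 17
Reactants: 28 3-hydroxy-4-methoxybenzoic acid (isovanillic acid)
Product: 30 3-[(tert-butyldimethylsilyl)oxy]-4-methoxybenzoic acid, via bis-silylated ester 29 (not isolated)
Conditions: t-BuMe2SiCl (2.3 equiv), imidazole, DMF, rt; then AcOH/THF/H2O, rt
Reagents that add atoms: tert-butylchlorodimethylsilane, CC(C)(C)[Si](C)(C)Cl
Why: Silylation of phenol and acid followed by selective hydrolysis of the labile silyl ester is the standard way to a phenol-protected benzoic acid.

Step 18
Reactants: 27 (3R,3aS,4R,8aR)-6,8a-dimethyl-3-(propan-2-yl)-3-[(triethylsilyl)oxy]-1,2,3,3a,4,7,8,8a-octahydroazulen-4-ol; 30 3-[(tert-butyldimethylsilyl)oxy]-4-methoxybenzoic acid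
Product: 31 (3R,3aS,4R,8aR)-6,8a-dimethyl-3-(propan-2-yl)-3-[(triethylsilyl)oxy]-1,2,3,3a,4,7,8,8a-octahydroazulen-4-yl 3-[(tert-butyldimethylsilyl)oxy]-4-methoxybenzoate
Conditions: DCC, DMAP (cat.), CH2Cl2, rt
Reagents that add atoms: none
Why: Steglich esterification acylates the secondary allylic alcohol with retention at C6, the tertiary oxygen being silylated.

Step 19
Reactants: 31 (3R,3aS,4R,8aR)-6,8a-dimethyl-3-(propan-2-yl)-3-[(triethylsilyl)oxy]-1,2,3,3a,4,7,8,8a-octahydroazulen-4-yl 3-[(tert-butyldimethylsilyl)oxy]-4-methoxybenzoate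
Product: 32 (3R,3aS,4R,8aR)-3-hydroxy-6,8a-dimethyl-3-(propan-2-yl)-1,2,3,3a,4,7,8,8a-octahydroazulen-4-yl 3-hydroxy-4-methoxybenzoate
Conditions: Bu4NF, AcOH, THF, 0 °C → rt
Reagents that add atoms: none
Why: Fluoride-mediated desilylation under buffered conditions should remove the aryl and the tertiary silyl ethers while leaving the allylic benzoate intact.

**Compound list**

1 | (2R)-2-hydroxy-3-methylbutanoic acid | CC(C)[C@@H](O)C(=O)O | starting material
2 | (2R,5R)-2-tert-butyl-5-(propan-2-yl)-1,3-dioxolan-4-one | CC(C)[C@H]1O[C@@H](C(C)(C)C)OC1=O | intermediate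
3 | 3-bromoprop-1-ene | C=CCBr | starting material
4 | lithium (2R)-2-tert-butyl-5-(propan-2-yl)-2H-1,3-dioxol-4-olate | CC(C)C1=C([O-])O[C@H](C(C)(C)C)O1.[Li+] | intermediate (not isolated)
5 | (2R,5R)-2-tert-butyl-5-(propan-2-yl)-5-(prop-2-en-1-yl)-1,3-dioxolan-4-one | CC(C)[C@@]1(CC=C)O[C@@H](C(C)(C)C)OC1=O | intermediate
6 | (2R)-2-hydroxy-N-methoxy-N-methyl-2-(propan-2-yl)pent-4-enamide | CC(C)[C@](O)(CC=C)C(=O)N(C)OC | intermediate
7 | (prop-1-en-2-yl)magnesium bromide | C=C(C)[Mg]Br | starting material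
8 | (4R)-4-hydroxy-2-methyl-4-(propan-2-yl)hepta-1,6-dien-3-one | CC(C)[C@](O)(CC=C)C(=O)C(C)=C | intermediate
9 | (5R)-5-hydroxy-2-methyl-5-(propan-2-yl)cyclopent-2-en-1-one | CC(C)[C@]1(O)CC=C(C)C1=O | intermediate
10 | propanoic anhydride | CCC(=O)OC(=O)CC | starting material
11 | (1R)-3-methyl-2-oxo-1-(propan-2-yl)cyclopent-3-en-1-yl propanoate | CCC(=O)O[C@@]1(C(C)C)CC=C(C)C1=O | intermediate
12 | lithium (5R)-2-methyl-5-(propanoyloxy)-5-(propan-2-yl)cyclopent-1-en-1-olate | CCC(=O)O[C@@]1(C(C)C)CCC(C)=C1[O-].[Li+] | intermediate (not isolated)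
13 | (1R)-3-methyl-1-(propan-2-yl)-2-[(trifluoromethanesulfonyl)oxy]cyclopent-2-en-1-yl propanoate | CCC(=O)O[C@@]1(C(C)C)CCC(C)=C1OS(=O)(=O)C(F)(F)F | intermediate
14 | tributyl(1-ethoxyethenyl)stannane | CCCC[Sn](CCCC)(CCCC)C(=C)OCC | starting material
15 | (1R)-2-(1-ethoxyethenyl)-3-methyl-1-(propan-2-yl)cyclopent-2-en-1-yl propanoate | CCC(=O)O[C@@]1(C(C)C)CCC(C)=C1C(=C)OCC | intermediate
16 | lithium 1-{[(1R)-2-(1-ethoxyethenyl)-3-methyl-1-(propan-2-yl)cyclopent-2-en-1-yl]oxy}prop-1-en-1-olate | CC=C([O-])O[C@@]1(C(C)C)CCC(C)=C1C(=C)OCC.[Li+] | intermediate (not isolated)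
17 | (1R)-2-(1-ethoxyethenyl)-3-methyl-1-(propan-2-yl)cyclopent-2-en-1-yl 2-diazopropanoate | CC(=[N+]=[N-])C(=O)O[C@@]1(C(C)C)CCC(C)=C1C(=C)OCC | intermediate
18 | (2S,4R,7R)-2-ethoxy-4,10-dimethyl-7-(propan-2-yl)-6-oxatricyclo[5.3.0.0(2,4)]dec-1(10)-en-5-one | O=C1O[C@@]2(C(C)C)CCC(C)=C2[C@@]3(OCC)C[C@@]13C | intermediate
19 | (2S,4R,7R)-2-ethoxy-4,10-dimethyl-7-(propan-2-yl)-6-oxatricyclo[5.3.0.0(2,4)]dec-1(10)-en-5-ol (hemiacetal epimers) | OC1O[C@@]2(C(C)C)CCC(C)=C2[C@@]3(OCC)C[C@@]13C | intermediate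
20 | methyltriphenylphosphonium bromide | C[P+](c1ccccc1)(c1ccccc1)c1ccccc1.[Br-] | starting material
21 | potassium (1R)-2-[(1S,2R)-1-ethoxy-2-formyl-2-methylcyclopropyl]-3-methyl-1-(propan-2-yl)cyclopent-2-en-1-olate | [K+].[O-][C@@]1(C(C)C)CCC(C)=C1[C@@]2(OCC)C[C@@]2(C)C=O | intermediate (not isolated)
22 | potassium (1R)-2-[(1R,2S)-2-ethenyl-1-ethoxy-2-methylcyclopropyl]-3-methyl-1-(propan-2-yl)cyclopent-2-en-1-olate | [K+].[O-][C@@]1(C(C)C)CCC(C)=C1[C@@]2(OCC)C[C@@]2(C)C=C | intermediate (not isolated)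
23 | triethyl({(1R)-2-[(1R,2S)-2-ethenyl-1-ethoxy-2-methylcyclopropyl]-3-methyl-1-(propan-2-yl)cyclopent-2-en-1-yl}oxy)silane (vinyl and cyclopentenyl cis on the cyclopropane) | CC[Si](CC)(CC)O[C@@]1(C(C)C)CCC(C)=C1[C@@]2(OCC)C[C@@]2(C)C=C | intermediate
24 | triethyl{[(3R,8aS)-4-ethoxy-6,8a-dimethyl-3-(propan-2-yl)-1,2,3,5,8,8a-hexahydroazulen-3-yl]oxy}silane | CCOC1=C2[C@](O[Si](CC)(CC)CC)(C(C)C)CC[C@@]2(C)CC=C(C)C1 | intermediate
25 | (3R,8aS)-6,8a-dimethyl-3-(propan-2-yl)-3-[(triethylsilyl)oxy]-1,2,3,3a,8,8a-hexahydroazulen-4(5H)-one (C3a epimers) | O=C1CC(C)=CC[C@]2(C)CC[C@@](O[Si](CC)(CC)CC)(C(C)C)C12 | intermediate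
26 | (3R,3aR,8aR)-6,8a-dimethyl-3-(propan-2-yl)-3-[(triethylsilyl)oxy]-2,3,3a,7,8,8a-hexahydroazulen-4(1H)-one | O=C1C=C(C)CC[C@]2(C)CC[C@@](O[Si](CC)(CC)CC)(C(C)C)[C@H]12 | intermediate
27 | (3R,3aS,4R,8aR)-6,8a-dimethyl-3-(propan-2-yl)-3-[(triethylsilyl)oxy]-1,2,3,3a,4,7,8,8a-octahydroazulen-4-ol | O[C@@H]1C=C(C)CC[C@]2(C)CC[C@@](O[Si](CC)(CC)CC)(C(C)C)[C@H]12 | intermediate
28 | 3-hydroxy-4-methoxybenzoic acid | COc1ccc(C(=O)O)cc1O | starting material
29 | tert-butyldimethylsilyl 3-[(tert-butyldimethylsilyl)oxy]-4-methoxybenzoate | COc1ccc(C(=O)O[Si](C)(C)C(C)(C)C)cc1O[Si](C)(C)C(C)(C)C | intermediate (not isolated)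
30 | 3-[(tert-butyldimethylsilyl)oxy]-4-methoxybenzoic acid | COc1ccc(C(=O)O)cc1O[Si](C)(C)C(C)(C)C | intermediate
31 | (3R,3aS,4R,8aR)-6,8a-dimethyl-3-(propan-2-yl)-3-[(triethylsilyl)oxy]-1,2,3,3a,4,7,8,8a-octahydroazulen-4-yl 3-[(tert-butyldimethylsilyl)oxy]-4-methoxybenzoate | COc1ccc(C(=O)O[C@@H]2C=C(C)CC[C@]3(C)CC[C@@](O[Si](CC)(CC)CC)(C(C)C)[C@H]23)cc1O[Si](C)(C)C(C)(C)C | intermediate
32 | (3R,3aS,4R,8aR)-3-hydroxy-6,8a-dimethyl-3-(propan-2-yl)-1,2,3,3a,4,7,8,8a-octahydroazulen-4-yl 3-hydroxy-4-methoxybenzoate | COc1ccc(C(=O)O[C@@H]2C=C(C)CC[C@]3(C)CC[C@@](O)(C(C)C)[C@H]23)cc1O | target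

**Count and risks**

Total step count: 19. Longest linear sequence: 18 steps (steps 1–16, 18 and 19); step 17 is the one-step side branch.

Steps most likely to fail:

1. Step 10. The methyl-bearing rhodium carbenoid may undergo 1,2-hydride shift to the acrylate, or insert into the isopropyl methine C–H, faster than it adds to the enol ether. The fallback sets out from 9 and comes back at 18; it makes the ring with a carbenoid that has no β-hydrogen and brings in the C8 methyl group afterwards. Acetylation of 9 (Ac2O, Sc(OSO2CF3)3) should give (1R)-3-methyl-2-oxo-1-(propan-2-yl)cyclopent-3-en-1-yl acetate F1. Reductive triflation as in step 7 should give (1R)-3-methyl-1-(propan-2-yl)-2-[(trifluoromethanesulfonyl)oxy]cyclopent-2-en-1-yl acetate F2, and Stille coupling with 14 as in step 8 should give (1R)-2-(1-ethoxyethenyl)-3-methyl-1-(propan-2-yl)cyclopent-2-en-1-yl acetate F3. Acylation of its enolate (LiN(SiMe3)2, CF3CO2CH2CF3, −78 °C) should give (1R)-2-(1-ethoxyethenyl)-3-methyl-1-(propan-2-yl)cyclopent-2-en-1-yl 4,4,4-trifluoro-3-oxobutanoate F4, which is not isolated. Mesyl azide and Et3N then effect diazo transfer with loss of the trifluoroacetyl group to give (1R)-2-(1-ethoxyethenyl)-3-methyl-1-(propan-2-yl)cyclopent-2-en-1-yl 2-diazoacetate F5. Cyclopropanation with Cu(C5H7O2)2 (copper bis(acetylacetonate)) in benzene at 80 °C should close (2R,4R,7R)-2-ethoxy-10-methyl-7-(propan-2-yl)-6-oxatricyclo[5.3.0.0(2,4)]dec-1(10)-en-5-one F6. Deprotonation at the ring-fusion cyclopropane carbon (LiN(i-Pr)2, THF, −78 °C) and MeI then methylates C8 with retention, since the lactone allows only the cis fusion, and gives 18.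

2. Step 15. The C5 enolate needed for epimerisation may expel triethylsilanolate from C4 (β-elimination), or the equilibration may stop short. The fallback sets out from 24 and comes back at 26; it replaces thermodynamic by kinetic control and never forms the C5 enolate. Hydrolysis of 24 with the hindered acid 2,6-di-tert-butylpyridinium trifluoromethanesulfonate in wet acetone at 0 °C should protonate C5 on the face opposite the silyl ether and give (3R,3aR,8aS)-6,8a-dimethyl-3-(propan-2-yl)-3-[(triethylsilyl)oxy]-1,2,3,3a,8,8a-hexahydroazulen-4(5H)-one F7. The alkene is then moved into conjugation with DABCO in CH2Cl2 at rt, a base that deprotonates only the doubly activated C7 methylene, to give 26.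

3. Step 16. Facial selectivity of hydride addition may be poor, because the required approach passes the angular methyl group. The fallback sets out from 26 and comes back at 31; it accepts the other face and inverts at the esterification. If reduction gives mainly (3R,3aS,4S,8aR)-6,8a-dimethyl-3-(propan-2-yl)-3-[(triethylsilyl)oxy]-1,2,3,3a,4,7,8,8a-octahydroazulen-4-ol F8, Mitsunobu esterification with 30 (PPh3, DIAD, PhMe, 0 °C → rt) inverts C6 and gives 31 directly.

**Further compounds**

F1 | step 10 | (1R)-3-methyl-2-oxo-1-(propan-2-yl)cyclopent-3-en-1-yl acetate | CC(=O)O[C@@]1(C(C)C)CC=C(C)C1=O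
F2 | step 10 | (1R)-3-methyl-1-(propan-2-yl)-2-[(trifluoromethanesulfonyl)oxy]cyclopent-2-en-1-yl acetate | CC(=O)O[C@@]1(C(C)C)CCC(C)=C1OS(=O)(=O)C(F)(F)F
F3 | step 10 | (1R)-2-(1-ethoxyethenyl)-3-methyl-1-(propan-2-yl)cyclopent-2-en-1-yl acetate | CC(=O)O[C@@]1(C(C)C)CCC(C)=C1C(=C)OCC
F4 | step 10 | (1R)-2-(1-ethoxyethenyl)-3-methyl-1-(propan-2-yl)cyclopent-2-en-1-yl 4,4,4-trifluoro-3-oxobutanoate | O=C(CC(=O)C(F)(F)F)O[C@@]1(C(C)C)CCC(C)=C1C(=C)OCC
F5 | step 10 | (1R)-2-(1-ethoxyethenyl)-3-methyl-1-(propan-2-yl)cyclopent-2-en-1-yl 2-diazoacetate | [N-]=[N+]=CC(=O)O[C@@]1(C(C)C)CCC(C)=C1C(=C)OCC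
F6 | step 10 | (2R,4R,7R)-2-ethoxy-10-methyl-7-(propan-2-yl)-6-oxatricyclo[5.3.0.0(2,4)]dec-1(10)-en-5-one | O=C1O[C@@]2(C(C)C)CCC(C)=C2[C@@]3(OCC)C[C@@H]13
F7 | step 15 | (3R,3aR,8aS)-6,8a-dimethyl-3-(propan-2-yl)-3-[(triethylsilyl)oxy]-1,2,3,3a,8,8a-hexahydroazulen-4(5H)-one | O=C1CC(C)=CC[C@]2(C)CC[C@@](O[Si](CC)(CC)CC)(C(C)C)[C@H]12
F8 | step 16 | (3R,3aS,4S,8aR)-6,8a-dimethyl-3-(propan-2-yl)-3-[(triethylsilyl)oxy]-1,2,3,3a,4,7,8,8a-octahydroazulen-4-ol | O[C@H]1C=C(C)CC[C@]2(C)CC[C@@](O[Si](CC)(CC)CC)(C(C)C)[C@H]12
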